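The leftover, the fraction of the charge that is not target, is easier to reckon with than the yield.

| flask | starting material | free catalyst | remark | time |
|---|---|---|---|---|
| birch | 0.28 M | 0.14 mM | run made earlier |  |
| oak | 0.28 M | 0.070 mM | run made earlier |  |
| maple | 0.28 M | 0.28 mM | run made earlier |  |
| cedar | 0.56 M | 0.14 mM | run made earlier |  |
| blue | 0.28 M | 0.14 mM | a single well-mixed tank run continuously and read at steady state, 12.5 h in it on average |  |
| amber | 0.28 M | 0.14 mM | one stirred flow tank at steady state, fed with the mixture as stated, mean residence time 2.5 h |  |
| ochre | 0.28 M (fed, over 2.00 h) | 0.14 mM | all but starting material at the start; starting material goes in evenly over 2.00 h, the run ends at 2.5 h | 2.5 h |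
| red | 0.28 M | 0.14 mM | everything together in a closed stirred flask, run for 2.5 h | 2.5 h |

- birch (time / min: target / %): 25.0: 30; 50.0: 45; 60.0: 49; 90.0: 55
- oak (time / min: target / %): 30.0: 17; 60.0: 28; 90.0: 36; 120: 38
- maple (time / min: target / %): 10.0: 28; 20.0: 42; 50.0: 67; 120: 74
- cedar (time / min: target / %): 10.0: 11; 20.0: 29; 50.0: 47; 120: 57

(standard deviation of a reading: 2 percentage points)

* order of the set-ups by the amount of target at the outlet or at the end, in percent of the starting material put in, highest first (blue / amber / ochre / red)
* amount of target at the outlet or at the end, in percent of the starting material put in, blue
* amount of target at the outlet or at the end, in percent of the starting material put in, amber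
* amount of target at the outlet or at the end, in percent of the starting material put in, ochre
* amount of target at the outlet or at the end, in percent of the starting material put in, red

- the stated concentrations are those of everything mixed, before any reaction; amounts are the same in each set-up
- the feed brings no volume worth counting
- the earlier runs were made in a closed, stirred flask

Does the leftover follow the charge of starting material? At 50.0 min it reads 55.0 % in the birch run and 53.0 % in the cedar run, although cedar holds 2.00 times the charge. So within the scatter the percent made does not follow the charge, as for a step first order in starting material, and the logarithm of the leftover is the number to work with.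

Does the leftover stop falling? In the oak run, target rises by 11 percentage points between 30.0 min and 60.0 min and by 2 points between 90.0 min and 120 min, less, so the climb slows; with a scatter of 2 points on each reading, that does not show a level.

How does the late leftover follow the catalyst? The catalyst reach, the natural logarithm of the reciprocal of the leftover at the last reading per mM of catalyst charged, is 6.83 mM⁻¹ from oak at 120 min. From maple at 120 min it reads 4.81 mM⁻¹, lower with more catalyst. Oak's reach gives red a leftover of 38.4 %, so this reckoning, which is not the forecast's, puts target at 61.6 %. The reach comes from closed flasks and makes no claim on the tanks or the feed.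

The forecast gives red > blue > amber > ochre, with 47 %, 42 %, 19 % and 57 % for blue, amber, ochre and red, on the ground that “the catalyst is dying, not the reaction reaching equilibrium”.

The flasks give red > ochre > amber > blue, with 27.6 %, 41.2 %, 48.5 % and 63.4 %.

    free catalyst + other conformer → free catalyst + isomer of the product A (k = 9500 M⁻¹ h⁻¹)
    free catalyst + other conformer → spent catalyst (k = 12.0 M⁻¹ h⁻¹)
    free catalyst ⇌ dormant form (K = 0.630, k = 0.300 h⁻¹)
    starting material + free catalyst → free catalyst + target (k = 7200 M⁻¹ h⁻¹)
    target + free catalyst ⇌ isomer of the product B + free catalyst, rate k5*[free catalyst]*[target] forward; the back reaction follows from the equilibrium constant (K = 2.20, k = 290 M⁻¹ h⁻¹)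
    starting material ⇌ other conformer (K = 3.10, k = 0.270 h⁻¹)

Red's result means a reach of 7.18 mM⁻¹, and its leftover holds 11.5 % as starting material. In red, the half-life of starting material by the target step, catalyst held at its charge, is 0.69 h, shorter than the 1.94 h relaxation half-life of starting material and other conformer. At 0.465 h the target step uses starting material 3.1 times as fast as the forward step to other conformer. In a neighbour flask, like red but with 3.5 × 10⁻⁵ M of catalyst, oak's reach gives 21.3 % target. That flask gives 22.5 %, with 31.0 % as other conformer.

The runs are simulated from invented constants, noise included.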